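The leftover is where I would start: how much starting material does the gas reach at all? Here is the job as it stands.

| flask | starting material | gas phase | time |
|---|---|---|---|
| Wednesday's | 0.30 M | 31 mM (held) | 5.0 h |
| Monday's | 0.60 M | 31 mM (held) | 5.0 h |
| Friday's | 1.2 M | 31 mM (held) | 5.0 h |
| Sunday's | 2.5 M | 31 mM (held) | 5.0 h |

    starting material + dissolved gas → target (k1 = 6.13 /M/min)
    crystals ⇌ target, rate k2*(cs2 - [target]) while solid is left; crystals form when [target] > cs2 (cs2 = 0.098 M, k2 = 0.0350 /min)
    target → over-reaction product (k3 = 7.97 × 10⁻⁶ /min)
    dissolved gas + target → over-reacted product (k4 = 19.3 /M/min)
    gas phase ⇌ dissolved gas, rate k5*(csat - [dissolved gas]) (k5 = 0.0530 /min, csat = 31 mM)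

- what is said of target includes crystals
- crystals is a solid; its amount is given per volume of the solution
- at the start none of the gas is dissolved
- "hardly changes" means that all values lie within two and a half points (for a concentration: within two and a half percent of the largest)
- run time (Wednesday's): 5.0 h

- amount of target at the end, in percent of the starting material charged for Wednesday's, Monday's, Friday's, Sunday's, in this order
- the shape of the row from first to last (hardly changes / falls, then rises / rises, then falls / rises all the way / falls all the way)

For your quick number, multiply the transfer coefficient by the saturation concentration and the run time, which gives 0.493 M. This is the gas budget, the gas that can enter per volume of solution while dissolved gas stays near zero. At Wednesday's charge, step 1 halves dissolved gas in 0.38 min, far less than the 18.9 min of the transfer, so I take the transfer as the rate-limiting step.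

Each starting material converted costs one gas, and each over-reacted product costs a second, so the budget puts two ceilings on target as a share of the charge. Where the charge exceeds the budget, target stays under budget over charge, which on Sunday's is 19.7%. Where the budget exceeds the charge, as on Wednesday's, and if the budget enters in full, target stays under two minus budget over charge, which is 35.7%. The ceilings cross at a charge equal to the budget, and Monday's already stands above that crossing. So I commit to a row that rises, then falls. I expect it to sit under these ceilings, since the selectivity factor, step 4 over step 1, is 3.15. I reach no point values.

Your hunch, the forecast, does give them: 7.7%, 19.3%, 21.3% and 14.9%, so that the row rises, then falls. Its ground is this: “the concentrated charges simply cannot convert much and end up with a capped percentage”. Both ends lie under my ceilings, but the points are the forecast's own.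

The flasks give 7.69%, 19.5%, 21.4% and 14.5%, so the row rises, then falls. It turns near 0.89 M of starting material, higher than the budget. Wednesday's flask spent 0.476 M of gas, counting the starting material consumed and the over-reacted product, against the budget of 0.493 M. On Sunday's, target with its crystals plus twice the over-reacted product comes to 19.7% of the charge, and the budget is 19.7% of that charge.

The constants used here are assumed; the flask was simulated.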